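## Retrosynthetic overview

1. Lepadin H ⇐ acidolysis of its N-tert-butylsulfonyl, O-silyl derivative ⇐ Mitsunobu coupling (inversion at C3) of an all-cis 3-hydroxy-decahydroquinoline with (2E,4E)-octa-2,4-dienoic acid.
2. That alcohol ⇐ three substrate-controlled reductions (C8a-OH to C8a-H, C4=C4a, C3=O) of a bicyclic 8a-hydroxy enone.
3. The 8a-hydroxy enone ⇐ aza-Achmatowicz ring expansion of an alpha-furyl sulfinamide. Ring B (the carbocycle) is bought inside the furan; ring A (the piperidine) is the only ring built, and it is built last.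
4. Key C2-C3 bond: a 2-metallated tetrahydrobenzofuran (masked acyl anion for C3) adds to (S)-N-tert-butanesulfinyl acetaldimine (C2, CH3, N).
5. Chiral furan ⇐ asymmetric hydrogenation ⇐ B-alkyl Suzuki coupling of 6,7-dihydrobenzofuran-4-yl triflate with the borane from (R)-oct-1-en-5-ol silyl ether ((R)-2-propyloxirane + allylmagnesium bromide).

Assumption: (R)-2-propyloxirane, 6,7-dihydrobenzofuran-4(5H)-one, (S)-2-methylpropane-2-sulfinamide and (E)-hex-2-enal are bought. TBS = tert-butyldimethylsilyl; Bus = tert-butylsulfonyl; lepadin numbering (N1, C2-C8a, side chain C1'-C8') is used in the explanations; "top face" is the face of H2, H4a, H5 and H8a in the target.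

## Route

Step 1
Reactants: 1 (R)-2-propyloxirane; 2 allylmagnesium bromide
Product: 3 (R)-oct-1-en-5-ol
Conditions: CuI (10 mol %), THF, -30 to 0 °C; then H2O
Reagents that add atoms: none
Why: Cu-catalysed SN2 epoxide opening by the allyl Grignard at the unsubstituted carbon, so the carbinol centre is untouched and stays R (it becomes C5').

Step 2
Reactants: 3 (R)-oct-1-en-5-ol
Product: 4 (R)-tert-butyldimethyl(oct-1-en-5-yloxy)silane
Conditions: TBSCl, imidazole, DMF, rt
Reagents that add atoms: tert-butyldimethylsilyl chloride, CC(C)(C)[Si](C)(C)Cl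
Why: Standard silyl ether protection, needed so that only the C3 hydroxyl is free in the later Mitsunobu step.

Step 3
Reactants: 5 6,7-dihydrobenzofuran-4(5H)-one
Product: 7 6,7-dihydrobenzofuran-4-yl trifluoromethanesulfonate, via lithium enolate 6 (not isolated)
Conditions: LiN(SiMe3)2, THF, -78 °C; PhNTf2, -78 °C to rt
Reagents that add atoms: N-phenylbis(trifluoromethanesulfonimide), O=S(=O)(N(c1ccccc1)S(=O)(=O)C(F)(F)F)C(F)(F)F
Why: Enol triflate formation; the ketone has only one enolisable position, so a single regioisomer forms.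

Step 4
Reactants: 4 (R)-tert-butyldimethyl(oct-1-en-5-yloxy)silane; 7 6,7-dihydrobenzofuran-4-yl trifluoromethanesulfonate
Product: 9 4-[(5R)-5-(TBSO)octyl]-6,7-dihydrobenzofuran, via alkylborane 8 (not isolated)
Conditions: 9-BBN, THF, rt; then 7, PdCl2(dppf) (5 mol %; dppf = 1,1'-bis(diphenylphosphino)ferrocene), aq K3PO4, DMF, 50 °C
Reagents that add atoms: none
Why: Anti-Markovnikov hydroboration followed by B-alkyl Suzuki-Miyaura coupling with the enol triflate attaches the complete C8 side chain to the future C5.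

Step 5
Reactants: 9 4-[(5R)-5-(TBSO)octyl]-6,7-dihydrobenzofuran
Product: 10 (4S)-4-[(5R)-5-(TBSO)octyl]-4,5,6,7-tetrahydrobenzofuran
Conditions: H2 (50 bar), [Ir(cod)(L)][B(C6H3-3,5-(CF3)2)4] (1 mol %; cod = 1,5-cyclooctadiene; L = (S)-4-tert-butyl-2-[2-(di-o-tolylphosphino)phenyl]-4,5-dihydrooxazole), CH2Cl2, rt
Reagents that add atoms: none
Why: Iridium-phosphinooxazoline asymmetric hydrogenation of a trisubstituted, arene-conjugated cyclic alkene, by analogy with 1-alkyl-3,4-dihydronaphthalenes; the catalyst sets the future C5 as S (the mirror-image ligand is used if the first run gives the 4R series), and the minor C5 epimer is removed by chromatography at 19 or 20.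

Step 6
Reactants: 11 (S)-2-methylpropane-2-sulfinamide; 12 acetaldehyde
Product: 13 (S,E)-N-ethylidene-2-methylpropane-2-sulfinamide
Conditions: CuSO4, CH2Cl2, rt
Reagents that add atoms: none
Why: Dehydrative condensation to the Ellman N-sulfinyl aldimine, which supplies C2, its methyl group, the nitrogen and the chiral controller.

Step 7
Reactants: 10 (4S)-4-[(5R)-5-(TBSO)octyl]-4,5,6,7-tetrahydrobenzofuran; 13 (S,E)-N-ethylidene-2-methylpropane-2-sulfinamide
Product: 16 (S)-N-[(1S)-1-{(4S)-4-[(5R)-5-(TBSO)octyl]-4,5,6,7-tetrahydrobenzofuran-2-yl}ethyl]-2-methylpropane-2-sulfinamide, via furyllithium 14 (not isolated), via furylmagnesium bromide 15 (not isolated)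
Conditions: n-BuLi, THF, -78 to 0 °C; MgBr2·OEt2, -78 °C; 13, toluene, -78 to -40 °C; then H2O
Reagents that add atoms: none
Why: Furan alpha-lithiation, transmetalation and Ellman 1,2-addition: the metallated furan carbon is a masked acyl anion (it becomes the C3 carbonyl in step 8), so the imine carbon C2 and the future carbonyl carbon C3, both normally electrophilic, are joined, and the magnesium-chelated chair transition state of the (S)-sulfinyl imine delivers the furyl group to the Re face to give 2S.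

Step 8
Reactants: 16 (S)-N-[(1S)-1-{(4S)-4-[(5R)-5-(TBSO)octyl]-4,5,6,7-tetrahydrobenzofuran-2-yl}ethyl]-2-methylpropane-2-sulfinamide
Product: 18 (2S,5S)-1-Bus-8a-hydroxy-2-methyl-5-[(5R)-5-(TBSO)octyl]-2,5,6,7,8,8a-hexahydroquinolin-3(1H)-one (8a epimers), via sulfonamide 17 (not isolated)
Conditions: mCPBA (2.5 equiv), CH2Cl2, 0 °C to rt
Reagents that add atoms: meta-chloroperoxybenzoic acid, OOC(=O)c1cccc(Cl)c1
Why: One-pot oxidation of the sulfinamide to the sulfonamide and aza-Achmatowicz ring expansion: the furan opens to a cis-enedione and the sulfonamide nitrogen closes onto the C8a carbonyl, which forms ring A and unmasks the C3 ketone without touching C2 or C5.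

Step 9
Reactants: 18 (2S,5S)-1-Bus-8a-hydroxy-2-methyl-5-[(5R)-5-(TBSO)octyl]-2,5,6,7,8,8a-hexahydroquinolin-3(1H)-one
Product: 19 (2S,5S,8aR)-1-Bus-2-methyl-5-[(5R)-5-(TBSO)octyl]-2,5,6,7,8,8a-hexahydroquinolin-3(1H)-one
Conditions: Et3SiH, BF3·OEt2, CH2Cl2, -78 to -40 °C
Reagents that add atoms: none
Why: Ionic hydrogenation through the N-sulfonyliminium ion; hydride adds axially on the top face, anti to the pseudoaxial C2 methyl (allylic 1,3-strain with the sulfonyl group) and to the C5 chain, giving the 2,6-cis piperidine (8aR).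

Step 10
Reactants: 19 (2S,5S,8aR)-1-Bus-2-methyl-5-[(5R)-5-(TBSO)octyl]-2,5,6,7,8,8a-hexahydroquinolin-3(1H)-one
Product: 20 (2S,4aS,5S,8aR)-1-Bus-2-methyl-5-[(5R)-5-(TBSO)octyl]octahydroquinolin-3(2H)-one
Conditions: H2 (1 atm), Pd/C, EtOAc, rt
Reagents that add atoms: none
Why: Heterogeneous syn hydrogenation of the enone from the convex top face, away from the C2 methyl, the C8 methylene and the C5 chain on the bottom face, puts H4a cis to H8a and H5 (cis ring fusion, 4aS).

Step 11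
Reactants: 20 (2S,4aS,5S,8aR)-1-Bus-2-methyl-5-[(5R)-5-(TBSO)octyl]octahydroquinolin-3(2H)-one
Product: 21 (2S,3S,4aS,5S,8aR)-1-Bus-2-methyl-5-[(5R)-5-(TBSO)octyl]decahydroquinolin-3-ol
Conditions: NaBH4, MeOH, -20 °C
Reagents that add atoms: none
Why: Axial hydride attack from the top face, anti to the axial C2 methyl, gives the equatorial 2,3-cis alcohol (3S), the epimer that the next step inverts.

Step 12
Reactants: 22 (E)-hex-2-enal; 23 malonic acid
Product: 25 (2E,4E)-octa-2,4-dienoic acid, via alkylidenemalonic acid 24 (not isolated)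
Conditions: pyridine, piperidine (cat.), 90 °C
Reagents that add atoms: none
Why: Knoevenagel-Doebner condensation with decarboxylation, the same way sorbic acid is made from crotonaldehyde, gives the 2E acid and keeps the 4E alkene.

Step 13
Reactants: 21 (2S,3S,4aS,5S,8aR)-1-Bus-2-methyl-5-[(5R)-5-(TBSO)octyl]decahydroquinolin-3-ol; 25 (2E,4E)-octa-2,4-dienoic acid
Product: 26 (2S,3R,4aS,5S,8aR)-1-Bus-2-methyl-5-[(5R)-5-(TBSO)octyl]decahydroquinolin-3-yl (2E,4E)-octa-2,4-dienoate
Conditions: PPh3, DIAD, toluene, 0 °C to rt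
Reagents that add atoms: none
Why: Mitsunobu esterification: SN2 attack of the carboxylate from the open top face inverts C3 to R and installs the dienoate in one operation, and the equatorial leaving group has no antiperiplanar hydrogen for elimination.

Step 14
Reactants: 26 (2S,3R,4aS,5S,8aR)-1-Bus-2-methyl-5-[(5R)-5-(TBSO)octyl]decahydroquinolin-3-yl (2E,4E)-octa-2,4-dienoate
Product: 28 lepadin H, via silyl ether amine 27 (not isolated)
Conditions: TfOH (0.1 M), anisole, CH2Cl2, 0 °C; then MeOH, 0 °C to rt; aq NaHCO3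
Reagents that add atoms: none
Why: Acidolytic cleavage of the Bus group (tert-butyl cation trapped by anisole, then loss of SO2) gives the amine silyl ether 27 as its triflate salt, and methanol added to the same acidic solution solvolyses the TBS ether, so the amine and the C5' alcohol are freed without touching the dienoate or any stereocentre.

## Compound list

1 | (R)-2-propyloxirane | CCC[C@@H]1CO1 | starting material
2 | allylmagnesium bromide | C=CC[Mg]Br | starting material
3 | (R)-oct-1-en-5-ol | C=CCC[C@H](O)CCC | intermediate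
4 | (R)-tert-butyldimethyl(oct-1-en-5-yloxy)silane | C=CCC[C@H](O[Si](C)(C)C(C)(C)C)CCC | intermediate
5 | 6,7-dihydrobenzofuran-4(5H)-one | O=C1CCCc2occc12 | starting material
6 | lithium 6,7-dihydrobenzofuran-4-olate (enolate of 5) | [Li]OC1=CCCc2occc12 | intermediate
7 | 6,7-dihydrobenzofuran-4-yl trifluoromethanesulfonate | O=S(=O)(OC1=CCCc2occc12)C(F)(F)F | intermediate
8 | 9-[(5R)-5-(tert-butyldimethylsilyloxy)octyl]-9-borabicyclo[3.3.1]nonane | C(CCC[C@H](O[Si](C)(C)C(C)(C)C)CCC)B1C2CCCC1CCC2 | intermediate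
9 | 4-[(5R)-5-(tert-butyldimethylsilyloxy)octyl]-6,7-dihydrobenzofuran | c1cc2C(CCCC[C@H](O[Si](C)(C)C(C)(C)C)CCC)=CCCc2o1 | intermediate
10 | (4S)-4-[(5R)-5-(tert-butyldimethylsilyloxy)octyl]-4,5,6,7-tetrahydrobenzofuran | c1cc2[C@@H](CCCC[C@H](O[Si](C)(C)C(C)(C)C)CCC)CCCc2o1 | intermediate
11 | (S)-2-methylpropane-2-sulfinamide | CC(C)(C)[S@](=O)N | starting material
12 | acetaldehyde | CC=O | starting material
13 | (S,E)-N-ethylidene-2-methylpropane-2-sulfinamide | CC(C)(C)[S@](=O)/N=C/C | intermediate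
14 | 2-lithio derivative of 10 | [Li]c1cc2[C@@H](CCCC[C@H](O[Si](C)(C)C(C)(C)C)CCC)CCCc2o1 | intermediate
15 | 2-(bromomagnesio) derivative of 10 | Br[Mg]c1cc2[C@@H](CCCC[C@H](O[Si](C)(C)C(C)(C)C)CCC)CCCc2o1 | intermediate
16 | (S)-N-[(1S)-1-{(4S)-4-[(5R)-5-(tert-butyldimethylsilyloxy)octyl]-4,5,6,7-tetrahydrobenzofuran-2-yl}ethyl]-2-methylpropane-2-sulfinamide | CC(C)(C)[S@](=O)N[C@@H](C)c1cc2[C@@H](CCCC[C@H](O[Si](C)(C)C(C)(C)C)CCC)CCCc2o1 | intermediate
17 | N-[(1S)-1-{(4S)-4-[(5R)-5-(tert-butyldimethylsilyloxy)octyl]-4,5,6,7-tetrahydrobenzofuran-2-yl}ethyl]-2-methylpropane-2-sulfonamide | CC(C)(C)S(=O)(=O)N[C@@H](C)c1cc2[C@@H](CCCC[C@H](O[Si](C)(C)C(C)(C)C)CCC)CCCc2o1 | intermediate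
18 | (2S,5S)-1-(tert-butylsulfonyl)-8a-hydroxy-2-methyl-5-[(5R)-5-(tert-butyldimethylsilyloxy)octyl]-2,5,6,7,8,8a-hexahydroquinolin-3(1H)-one, mixture of 8a epimers | O=C1C=C2[C@@H](CCCC[C@H](O[Si](C)(C)C(C)(C)C)CCC)CCCC2(O)N(S(=O)(=O)C(C)(C)C)[C@H]1C | intermediate
19 | (2S,5S,8aR)-1-(tert-butylsulfonyl)-2-methyl-5-[(5R)-5-(tert-butyldimethylsilyloxy)octyl]-2,5,6,7,8,8a-hexahydroquinolin-3(1H)-one | O=C1C=C2[C@@H](CCCC[C@H](O[Si](C)(C)C(C)(C)C)CCC)CCC[C@H]2N(S(=O)(=O)C(C)(C)C)[C@H]1C | intermediate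
20 | (2S,4aS,5S,8aR)-1-(tert-butylsulfonyl)-2-methyl-5-[(5R)-5-(tert-butyldimethylsilyloxy)octyl]octahydroquinolin-3(2H)-one | O=C1C[C@H]2[C@@H](CCCC[C@H](O[Si](C)(C)C(C)(C)C)CCC)CCC[C@H]2N(S(=O)(=O)C(C)(C)C)[C@H]1C | intermediate
21 | (2S,3S,4aS,5S,8aR)-1-(tert-butylsulfonyl)-2-methyl-5-[(5R)-5-(tert-butyldimethylsilyloxy)octyl]decahydroquinolin-3-ol | O[C@H]1C[C@H]2[C@@H](CCCC[C@H](O[Si](C)(C)C(C)(C)C)CCC)CCC[C@H]2N(S(=O)(=O)C(C)(C)C)[C@H]1C | intermediate
22 | (E)-hex-2-enal | CCC/C=C/C=O | starting material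
23 | malonic acid | OC(=O)CC(=O)O | starting material
24 | 2-[(E)-hex-2-en-1-ylidene]malonic acid | CCC/C=C/C=C(C(=O)O)C(=O)O | intermediate
25 | (2E,4E)-octa-2,4-dienoic acid | CCC/C=C/C=C/C(=O)O | intermediate
26 | (2S,3R,4aS,5S,8aR)-1-(tert-butylsulfonyl)-2-methyl-5-[(5R)-5-(tert-butyldimethylsilyloxy)octyl]decahydroquinolin-3-yl (2E,4E)-octa-2,4-dienoate | CCC/C=C/C=C/C(=O)O[C@@H]1C[C@H]2[C@@H](CCCC[C@H](O[Si](C)(C)C(C)(C)C)CCC)CCC[C@H]2N(S(=O)(=O)C(C)(C)C)[C@H]1C | intermediate
27 | (2S,3R,4aS,5S,8aR)-2-methyl-5-[(5R)-5-(tert-butyldimethylsilyloxy)octyl]decahydroquinolin-3-yl (2E,4E)-octa-2,4-dienoate (silyl ether amine) | CCC/C=C/C=C/C(=O)O[C@@H]1C[C@H]2[C@@H](CCCC[C@H](O[Si](C)(C)C(C)(C)C)CCC)CCC[C@H]2N[C@H]1C | intermediate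
28 | lepadin H, (2S,3R,4aS,5S,8aR)-5-[(5R)-5-hydroxyoctyl]-2-methyldecahydroquinolin-3-yl (2E,4E)-octa-2,4-dienoate | CCC/C=C/C=C/C(=O)O[C@@H]1C[C@H]2[C@@H](CCCC[C@H](O)CCC)CCC[C@H]2N[C@H]1C | target

## Step count and risks

Total steps: 14. Longest linear sequence: 11 (steps 1, 2, 4, 5, 7, 8, 9, 10, 11, 13, 14).

Most likely to fail, in route order:

Step 5. The enantioselective hydrogenation of a furan-conjugated cyclic alkene has only carbocyclic precedent, and because the side chain is already chiral, imperfect selectivity shows up as a C5 diastereomer. The fallback sets C5 by asymmetric conjugate addition and builds the furan afterwards; it sets out from 4 and returns at 10. Hydrozirconation of 4 with Cp2Zr(H)Cl gives chlorobis(cyclopentadienyl)[(5R)-5-(TBSO)octyl]zirconium F1. This adds to cyclohex-2-en-1-one under (CuOTf)2·C6H6/chiral phosphoramidite catalysis with Me3SiCl to give (S)-3-[(5R)-5-(TBSO)octyl]-1-(trimethylsilyloxy)cyclohex-1-ene F2, kept as the silyl enol ether by a non-aqueous work-up. Regiospecific allylation with allyl methyl carbonate and Pd2(dba)3/1,2-bis(diphenylphosphino)ethane gives (2R,3S)-2-allyl-3-[(5R)-5-(TBSO)octyl]cyclohexan-1-one F3. Ozonolysis (O3, then Me2S) gives 2-{(1R,2S)-2-[(5R)-5-(TBSO)octyl]-6-oxocyclohexyl}acetaldehyde F4, and TsOH in toluene closes the furan (Paal-Knorr) to 10.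

Step 7. The acetaldehyde-derived imine is enolisable and the facial selectivity depends on keeping the magnesium chelate intact. The fallback keeps the furyl anion as the carbon nucleophile but makes the stereocentre by reduction; it sets out from 10 (through 14) and returns at 16. Furyllithium 14 is acylated with N-methoxy-N-methylacetamide to give 1-{(4S)-4-[(5R)-5-(TBSO)octyl]-4,5,6,7-tetrahydrobenzofuran-2-yl}ethan-1-one F5. Condensation with 11 and Ti(OEt)4 gives (S,E)-N-[1-{(4S)-4-[(5R)-5-(TBSO)octyl]-4,5,6,7-tetrahydrobenzofuran-2-yl}ethylidene]-2-methylpropane-2-sulfinamide F6. Reduction with NaBH4 in wet THF at -48 °C (cyclic transition state, hydride to the face of the sulfinyl oxygen) gives 16.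

Step 13. This is a Mitsunobu reaction on a hindered secondary alcohol next to an axial methyl, with a carboxylic acid of only moderate acidity. The fallback separates activation from displacement; it sets out from 21 and returns at 26. MsCl/Et3N gives (2S,3S,4aS,5S,8aR)-1-Bus-2-methyl-5-[(5R)-5-(TBSO)octyl]decahydroquinolin-3-yl methanesulfonate F7. Heating it with cesium (2E,4E)-octa-2,4-dienoate F8 (from 25 and Cs2CO3) and 18-crown-6 in toluene at 80 °C displaces the mesylate with inversion to give 26.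

Further compounds

F1 | step 5 | chlorobis(cyclopentadienyl)[(5R)-5-(tert-butyldimethylsilyloxy)octyl]zirconium | Cl[Zr](CCCC[C@H](O[Si](C)(C)C(C)(C)C)CCC)(C1C=CC=C1)C1C=CC=C1
F2 | step 5 | (S)-3-[(5R)-5-(tert-butyldimethylsilyloxy)octyl]-1-(trimethylsilyloxy)cyclohex-1-ene | C[Si](C)(C)OC1=C[C@@H](CCCC[C@H](O[Si](C)(C)C(C)(C)C)CCC)CCC1
F3 | step 5 | (2R,3S)-2-allyl-3-[(5R)-5-(tert-butyldimethylsilyloxy)octyl]cyclohexan-1-one | C=CC[C@@H]1[C@@H](CCCC[C@H](O[Si](C)(C)C(C)(C)C)CCC)CCCC1=O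
F4 | step 5 | 2-{(1R,2S)-2-[(5R)-5-(tert-butyldimethylsilyloxy)octyl]-6-oxocyclohexyl}acetaldehyde | O=CC[C@@H]1[C@@H](CCCC[C@H](O[Si](C)(C)C(C)(C)C)CCC)CCCC1=O
F5 | step 7 | 1-{(4S)-4-[(5R)-5-(tert-butyldimethylsilyloxy)octyl]-4,5,6,7-tetrahydrobenzofuran-2-yl}ethan-1-one | CC(=O)c1cc2[C@@H](CCCC[C@H](O[Si](C)(C)C(C)(C)C)CCC)CCCc2o1
F6 | step 7 | (S,E)-N-[1-{(4S)-4-[(5R)-5-(tert-butyldimethylsilyloxy)octyl]-4,5,6,7-tetrahydrobenzofuran-2-yl}ethylidene]-2-methylpropane-2-sulfinamide | CC(C)(C)[S@](=O)/N=C(\C)c1cc2[C@@H](CCCC[C@H](O[Si](C)(C)C(C)(C)C)CCC)CCCc2o1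
F7 | step 13 | (2S,3S,4aS,5S,8aR)-1-(tert-butylsulfonyl)-2-methyl-5-[(5R)-5-(tert-butyldimethylsilyloxy)octyl]decahydroquinolin-3-yl methanesulfonate | CS(=O)(=O)O[C@H]1C[C@H]2[C@@H](CCCC[C@H](O[Si](C)(C)C(C)(C)C)CCC)CCC[C@H]2N(S(=O)(=O)C(C)(C)C)[C@H]1C
F8 | step 13 | cesium (2E,4E)-octa-2,4-dienoate | [Cs+].CCC/C=C/C=C/C(=O)[O-]
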